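## Analysis of the target

Locants: the carbocycle is numbered C1–C11 round its perimeter. C1 is the ketone carbon, C2=C3 the enone alkene (methyl on C3), C6 carries the gem-dimethyl group, C7 the O-angelate, C9 the O-tiglate and C10 a methyl group. The cross-ring bonds C4–C10 and C5–C11 close the cyclobutane C4–C5–C11–C10. Ring A is the six-membered enone ring (C1–C5, C11); ring B is the seven-membered ring containing C5–C10.

Target 36 is a longipinane-type tricycle: a bicyclo[3.1.1]hept-3-en-2-one (ring A plus the cyclobutane) whose two one-carbon bridges, C5 and C10, are tied together by C6–C9 into ring B. Four of the six stereocentres (C4, C5, C10, C11) lie on the cyclobutane and are fixed relative to each other by the ring fusions. The C1–C3 bridge lies on one face of the four-membered ring and ring B on the other, so the C10 methyl is syn to the enone bridge and C6 and C9 are syn to each other. The other two, C7 and C9, carry trans acyloxy groups (C9–O on the C11 side, C7–O on the C4 side). They sense the chirality of the core only through the remote difference between C1=O and C3–CH3, so they cannot be expected to follow from the core. Sensitive groups are the angelate (Z to E isomerisation), the tiglate, the enone, and the cyclobutane, which opens or rearranges when a radical or cation is generated on an attached carbon. The hard parts are the strained ring with quaternary C10 bearing two different carbon substituents, and the cis placement of the bulky C6 and C9 groups across that ring. The strategy rests on one feature: the C10 methyl can be read as a reduced carboxyl and C4 is allylic to C2=C3. C4–C10 is therefore the σ-bond of a γ,δ-unsaturated acid, a Claisen bond. Its allylic ester oxygen belongs on C2 of a cyclohexene that carries the enolate carbon C10 on C11.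

## Retrosynthetic reasoning

**Esters (36 ⇒ 33 + 34; 33 ⇒ 31 + 32).** The C7–O acyl bond is cut last because the Z-configured ester is the group most easily lost. The C9 tiglate is not cut as a plain ester bond: the C9–O acyl bond and the C7–H bond are cut together, leading back to β-hydroxy ketone 31 and aldehyde 32. This gains two things: the hydroxyl on C9 sets C7 (anti), and the two ring-B oxygens are told apart without protecting groups. The forward reaction must pass the hemiacetal hydride to C7 only.

**C9–O (31 ⇒ 29).** The tricyclic core is nearly mirror-symmetric about the plane through ring B, so a direct aldol would create C9 without control. Cutting C9–O instead leads to ring-B enone 29, where the oxygen can be added under catalyst control. The forward reaction is a face-selective conjugate borylation followed by oxidation.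

**Ring B (29 ⇒ 28).** The C8=C9 bond is cut as an aldol condensation. Ring B is closed late because C6 and C9 are already held syn on the cyclobutane, C8 is the only enolisable carbon that can reach an electrophile, and the C9 aldehyde cannot enolise.

**Oxidation levels (28 ⇒ 27 ⇒ 26 ⇒ 25 ⇒ 24).** The three carbonyls of 28 come from triol 27. C8 is added to a C7 aldehyde. That aldehyde, the C9 carbinol and the C1 carbinol all come from one hydride reduction of 25. The C1 oxygen is introduced by allylic oxidation of 24, while only an ester and an amide are present. This order ensures no organometallic meets the enone and no oxidant meets an aldehyde.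

**C10 methyl (24 ⇒ 22 ⇒ 20).** The methyl is traced to the carboxyl of acid 20 through a primary alcohol. A hydride displacement is chosen because it avoids a radical or cation next to the cyclobutane.

**Key disconnection (20 ⇒ 17).** The C4–C10 bond is cut by a retro-[3,3] shift. This places the ester oxygen on C2, moves the alkene to C3=C4 and opens the cyclobutane, giving bridged lactone 17. One pericyclic step then builds the strained ring, the quaternary centre and the C4 stereocentre, and the tether decides which carboxyl becomes the methyl. Cutting C5–C11 or C10–C11 instead would lose this built-in differentiation.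

**Lactone precursor (17 ⇒ 15 ⇒ 13 ⇒ 12).** The lactone C–O bond is cut to a cis hydroxy malonate, which comes from enone 15 by reduction from the open face. The C3 methyl is removed to give enone 13 (it is installed by iodination and cross-coupling), and the C2 oxygen is removed to give cyclohexene 12. This avoids building a tertiary carbinol by a facially unselective carbonyl addition.

**C5–C6 (12 ⇒ 10 ⇒ 7).** The C5–C6 bond is cut by a retro-Ireland–Claisen shift to allylic isobutyrate 7. The forward shift is suprafacial, so it places the bulky C6 group cis to the malonate on C11. An intermolecular addition would not give this contra-steric arrangement.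

**Absolute configuration (7 ⇒ 5 + 6; 5 ⇒ 3 + 4; 3 ⇒ 1).** The C11–C10 bond is cut to meso diester 5 and malonate 6. Desymmetrisation sets C11, and every later stereocentre is relayed from it.

## Alternatives that were turned down

**Alternative 1:** Both cyclobutane bonds C5–C11 and C4–C10 are cut at once, unfolding ring A and the four-membered ring to the acyclic (2E,6E)-dienoyl chloride A1. In the forward step an amine base dehydrochlorinates A1, and the resulting ketene function adds across C10=C11 in an intramolecular [2+2] to give cyclobutanone A2.
- **For:** A2 is reached from an open chain in one step; the quaternary C10 follows from the alkene geometry; and this type of cycloaddition to bicyclo[3.1.1]heptan-6-ones is well established. On precedent for the ring-forming event it is stronger than the chosen route.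
- **Against:** In A2 the carbonyl sits on C5, which in the target is a C–H carbon bonded to C6. Ring B would have to be closed by adding a fully substituted C6 nucleophile to a hindered cyclobutanone, and the tertiary oxygen then removed with control of C5 on a strained ring. The exocyclic methylene must also be moved into the ring and C1 oxidised, and the face of the cycloaddition depends on 1,2-induction from C9 alone.
- **Comparison:** The chosen route gives up some precedent. In return it has C5 in the correct oxidation state with C6 attached, absolute control from one catalytic desymmetrisation, and the two C10 substituents differentiated by the tether.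

**Alternative 2:** Only C10–C11 is cut, leading to a cis-fused bicyclo[5.4.0]undecane with both rings preformed, used as bis(silyl enol ether) A3. One-electron oxidation couples C10 to C11 to give tricyclic dione A4.
- **For:** Rings A and B come from reliable annulation chemistry. C1 and C9 already carry their oxygens. The endgame is the shortest of all, and here it is stronger than the chosen route.
- **Against:** The coupling must close a four-membered ring between a fully substituted enol carbon and the α′-carbon of a cross-conjugated dienol ether. That closure is slow for radical or radical-cation intermediates, which have easier paths (desilylation, dimerisation, reaction at the dienol terminus), and the strained 1,4-diketone product can re-open by the reverse electron transfer. The C9 and C7 carbinols still need control that the core cannot give.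
- **Comparison:** The chosen route is longer, but its key bond forms through a concerted six-centre shift whose geometry fixes the stereochemistry.

**Alternative 3:** C10–C11 is traced back to a norbornene in which C10 bridges C1 and C4. Silyloxycyclopentadiene A5, with a tethered (E)-nitroalkene, undergoes an intramolecular Diels–Alder reaction forming C4–C5 and C1–C11 to give nitronorbornene A6. Reduction, diazotisation and a 1,2-shift of C10 from C1 to C11 would then convert the norbornane into the bicyclo[3.1.1]heptanone.
- **For:** The cycloaddition sets four core stereocentres and closes ring B in one step. C7 and C9 are already in the tether, set by acyclic stereocontrol. On ring-B stereochemistry it is clearly stronger than the chosen route, which needs a separate catalyst-controlled step for C9.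
- **Against:** A5 is a long, linear target in itself (quaternary C10 next to C9 on a regiodefined silyloxycyclopentadiene). The ring switch runs towards the more strained skeleton. It requires the C1–C10 bond, and not the vinyl bond or a hydride, to migrate to the diazonium carbon, in a system prone to Wagner–Meerwein scrambling.
- **Comparison:** The chosen route offers a much shorter approach to the bicyclo[3.1.1] core and a stereospecific key step. It pays for this with a later, reagent-controlled introduction of the C9 oxygen.

Key step: step 10

Assumptions (remarks on the chemistry):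
- The (S,S)-enantiomer of the diaminocyclohexane bis(2-diphenylphosphinobenzamide) ligand is taken to ionise the ester on the carbon that becomes C11 (R) in step 3; if the sense of induction is the opposite, the (R,R)-ligand is used and nothing else changes.
- In step 18 the antipode of the bisphosphine that places boron on the C11-side face of C9 is chosen in the same way.
- C10 of lactone 17 is epimerisable; it is drawn as one epimer and either epimer serves.

## Route

Step 1
Reactants: 1 cyclohexa-1,3-diene
Product: 3 cis-cyclohex-2-ene-1,4-diol, via endoperoxide 2 (not isolated)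
Conditions: O2, tetraphenylporphyrin (cat.), hν, CH2Cl2, 0 °C; then Zn, AcOH, 0 °C → rt
Reagents that add atoms: dioxygen, O=O
Why: Singlet-oxygen [4+2] cycloaddition places both oxygens on one face of the diene, and reductive O–O cleavage leaves the C–O bonds untouched, so the meso cis-diol should result.

Step 2
Reactants: 3 cis-cyclohex-2-ene-1,4-diol; 4 2-methylpropanoyl chloride
Product: 5 cis-cyclohex-2-ene-1,4-diyl bis(2-methylpropanoate)
Conditions: 4 (2.4 equiv), pyridine, 4-(dimethylamino)pyridine (cat.), CH2Cl2, 0 °C → rt
Reagents that add atoms: none
Why: Routine acylation of two secondary allylic alcohols; the isobutyrate serves as leaving group in step 3 and as the source of C6 and C7 in step 4.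

Step 3
Reactants: 5 cis-cyclohex-2-ene-1,4-diyl bis(2-methylpropanoate); 6 dimethyl malonate
Product: 7 dimethyl 2-[(1R,4S)-4-(2-methylpropanoyloxy)cyclohex-2-en-1-yl]propanedioate
Conditions: 6 (1.3 equiv), NaH (1.2 equiv), [Pd(C3H5)Cl]2 (2.5 mol%), (1S,2S)-N,N'-bis[2-(diphenylphosphino)benzoyl]cyclohexane-1,2-diamine (7.5 mol%), THF, 0 °C
Reagents that add atoms: none
Why: Tsuji–Trost asymmetric allylic alkylation used as a desymmetrisation: the chiral zerovalent palladium complex ionises one enantiotopic ester with inversion and the malonate anion attacks the allyl terminus remote from the surviving ester anti to the metal, so the malonate ends cis to that ester (net retention) and C11 is set as R; the product is a mismatched substrate for a second ionisation.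

Step 4
Reactants: 7 dimethyl 2-[(1R,4S)-4-(2-methylpropanoyloxy)cyclohex-2-en-1-yl]propanedioate
Product: 10 2-[(1S,6R)-6-(1,3-dimethoxy-1,3-dioxopropan-2-yl)cyclohex-2-en-1-yl]-2-methylpropanoic acid, via bis(silyl ketene acetal) 8 (not isolated), via silyl ester 9 (not isolated)
Conditions: LiN(i-Pr)2 (2.3 equiv), THF, −78 °C; Me3SiCl (2.6 equiv); −78 → 60 °C; then 1 M HCl
Reagents that add atoms: none
Why: Ireland–Claisen rearrangement: the first equivalent of base holds the malonate as its enolate and the second enolises the isobutyrate; the suprafacial [3,3] shift forms C5–C6 on the face that carried the C3 oxygen, which sets C5 (S) with C6 cis to the malonate on C11 and moves the alkene to C3=C4.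

Step 5
Reactants: 10 2-[(1S,6R)-6-(1,3-dimethoxy-1,3-dioxopropan-2-yl)cyclohex-2-en-1-yl]-2-methylpropanoic acid
Product: 12 dimethyl 2-[(1R,2S)-2-[1-[methoxy(methyl)amino]-2-methyl-1-oxopropan-2-yl]cyclohex-3-en-1-yl]propanedioate, via acid chloride 11 (not isolated)
Conditions: (COCl)2, DMF (cat.), CH2Cl2, 0 °C; then MeNH(OMe)·HCl, pyridine, 0 °C → rt
Reagents that add atoms: N,O-dimethylhydroxylamine hydrochloride, CNOC.Cl
Why: The acid chloride overcomes the hindrance of the α-quaternary acid; the N-methoxy-N-methylamide is inert to the oxidations, the borohydride reductions and the silylation that follow and keeps C7 at the acyl level.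

Step 6
Reactants: 12 dimethyl 2-[(1R,2S)-2-[1-[methoxy(methyl)amino]-2-methyl-1-oxopropan-2-yl]cyclohex-3-en-1-yl]propanedioate
Product: 13 dimethyl 2-[(1R,2S)-2-[1-[methoxy(methyl)amino]-2-methyl-1-oxopropan-2-yl]-5-oxocyclohex-3-en-1-yl]propanedioate
Conditions: Rh2(C6H10NO)4 (dirhodium tetracaprolactamate, 1 mol%), t-BuOOH (70% in water, 5 equiv), K2CO3 (0.5 equiv), CH2Cl2, rt
Reagents that add atoms: tert-butyl hydroperoxide, CC(C)(C)OO
Why: Catalytic allylic C–H oxidation by tert-butylperoxyl radicals: C2 is the only allylic methylene, whereas the tertiary C5–H is flanked by the quaternary C6 and cannot lead to a ketone, so the C2 enone with C3=C4 retained is expected.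

Step 7
Reactants: 13 dimethyl 2-[(1R,2S)-2-[1-[methoxy(methyl)amino]-2-methyl-1-oxopropan-2-yl]-5-oxocyclohex-3-en-1-yl]propanedioate
Product: 14 α-iodoenone (iodine on C3 of 13)
Conditions: I2 (1.5 equiv), pyridine–CH2Cl2 (1:1), 0 °C → rt
Reagents that add atoms: iodine, II
Why: α-Iodination of an enone by conjugate addition of pyridine, iodination of the enolate and elimination; C3 is the only position that can react this way.

Step 8
Reactants: 14 α-iodoenone (iodine on C3 of 13)
Product: 15 α-methyl enone (methyl on C3)
Conditions: Me4Sn (2 equiv), Pd2(dba)3 (2.5 mol%, dba = dibenzylideneacetone), AsPh3 (10 mol%), CuI (10 mol%), N-methylpyrrolidone, 60 °C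
Reagents that add atoms: tetramethylstannane, C[Sn](C)(C)C
Why: Stille coupling of an α-iodoenone under neutral conditions, which the acidic malonate tolerates; it places the C3 methyl without creating a stereocentre.

Step 9
Reactants: 15 α-methyl enone (methyl on C3)
Product: 17 bridged malonate lactone (precursor of the key step), via cis allylic alcohol 16 (not isolated)
Conditions: NaBH4, CeCl3·7H2O, MeOH, −40 °C; work-up; then DBU (0.2 equiv), 4 Å molecular sieves, toluene, 80 °C
Reagents that add atoms: none
Why: Luche 1,2-reduction with hydride entering from the face opposite the two cis ring substituents (as in carvone to cis-carveol) should give the C2 hydroxyl cis to both; with C6 equatorial this hydroxyl and C10 are 1,3-diaxial, so base-catalysed transesterification onto either malonate ester closes the bridged δ-lactone.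

Step 10
Reactants: 17 bridged malonate lactone (precursor of the key step)
Product: 20 bicyclo[3.1.1]heptene acid ester (C10 acid syn to C1–C3 and C10 methyl ester anti), via silyl ketene acetal 18 (not isolated), via silyl ester 19 (not isolated)
Conditions: TBSOTf (2.5 equiv), NEt3 (6 equiv), toluene, 0 °C → 110 °C (sealed tube); then K2CO3, MeOH–H2O; aqueous citric acid
Reagents that add atoms: none
Why: Proposed new method: soft enolisation of the malonate-type lactone with the silyl triflate and NEt3 should give the endocyclic O-silyl ketene acetal 18, whose C10=C(OSi)–O–C2–C3=C4 array is held in a boat-like six-centre geometry because the ester oxygen on C2 and C10 on C11 are 1,3-diaxial on the cyclohexene, and heating should then trigger the [3,3] shift; the closest known reaction type is the Ireland–Claisen ring contraction of alkenyl lactones to cis-2-alkenylcycloalkanecarboxylic acids, which has not been shown for a bridged lactone that must deliver a bicyclo[3.1.1]heptene. The four-membered ring C4–C5–C11–C10 is closed by the sigmatropic C4–C10 bond itself, as a transannular contraction of the eight-membered perimeter O–C(=O)–C10–C11–C5–C4=C3–C2, and not by an ionic exo or endo cyclisation. C4 is set by suprafacial transfer from the C2 carbinol: C10 bonds to the alkene face from which the C2–O bond leaves, the face that already carries C10 and C6. Quaternary C10 is set by the tether: the carboxyl that was the lactone carbonyl must end on the side of C2, syn to the new C1–C2=C3 bridge, and the free ester ends anti, next to C6; the C10 configuration of 17 is erased in 18, so both epimers converge. The selectivity needed is bonding of C10 to C4 and not to C2, and rearrangement in preference to ionisation of the allylic C2–O bond; only C4 is within reach of C10 in the tethered array, and the excess amine keeps the medium free of acid. Silyl transfer between the two carbonyl oxygens of the malonate unit is fast, so the productive ketene acetal stays available. The driving force is the silyl ester and the trisubstituted C2=C3 alkene set against the strain of the bicycle and the syn-1,3 contact of C6 with the ester on C10, which is why prolonged heating is planned. Mild hydrolysis of silyl ester 19 gives acid 20.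

Step 11
Reactants: 20 bicyclo[3.1.1]heptene acid ester (C10 acid syn to C1–C3 and C10 methyl ester anti)
Product: 22 hydroxymethyl ester (C10 CH2OH syn to C1–C3), via acyl imidazolide 21 (not isolated)
Conditions: 1,1'-carbonyldiimidazole, THF, rt; then NaBH4, H2O, 0 °C
Reagents that add atoms: none
Why: Activation as the acyl imidazolide and borohydride reduction is selective for the acid over the methyl ester and the N-methoxy-N-methylamide and, unlike a borane, leaves C2=C3 alone.

Step 12
Reactants: 22 hydroxymethyl ester (C10 CH2OH syn to C1–C3)
Product: 24 C10-methyl ester, via triflate 23 (not isolated)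
Conditions: Tf2O, pyridine, CH2Cl2, −40 °C; then n-Bu4NBH4, THF, −40 → 25 °C
Reagents that add atoms: none
Why: Hydride displacement of a primary triflate is a two-electron substitution, so no radical or cation is formed on the carbon attached to the cyclobutane, and the geminal ester disfavours ionisation; ester and amide are inert to the borohydride, and the new methyl is the one syn to the C1–C3 bridge.

Step 13
Reactants: 24 C10-methyl ester
Product: 25 ring-A enone (C1 ketone)
Conditions: Rh2(C6H10NO)4 (1 mol%), t-BuOOH (70% in water, 5 equiv), K2CO3 (0.5 equiv), CH2Cl2, rt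
Reagents that add atoms: tert-butyl hydroperoxide, CC(C)(C)OO
Why: Allylic oxidation of the same kind as α-pinene to verbenone: C1 is the only allylic methylene (C4 is a bridgehead) and only an ester and an amide are present, so the C1 enone is expected.

Step 14
Reactants: 25 ring-A enone (C1 ketone)
Product: 26 diol aldehyde (C1 carbinol with C9 CH2OH and C7 aldehyde)
Conditions: i-Bu2AlH (6 equiv), CH2Cl2, −78 → 0 °C; aqueous potassium sodium tartrate
Reagents that add atoms: none
Why: One hydride reagent does three jobs: the ester gives the C9 primary alcohol, the N-methoxy-N-methylamide stops at the aldehyde through its stable aluminium chelate, and the enone is reduced 1,2 from the less hindered C5 side (the C1 configuration is immaterial).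

Step 15
Reactants: 26 diol aldehyde (C1 carbinol with C9 CH2OH and C7 aldehyde)
Product: 27 triol (C7 carbinol as a mixture of epimers)
Conditions: MeMgBr (5 equiv), THF, −78 → 0 °C; aqueous NH4Cl
Reagents that add atoms: methylmagnesium bromide, C[Mg]Br
Why: Grignard addition to the only carbonyl group present brings in C8; the configuration of the new C7 carbinol does not matter because it is oxidised in the next step.

Step 16
Reactants: 27 triol (C7 carbinol as a mixture of epimers)
Product: 28 keto aldehyde enone (C1 enone with C7 methyl ketone and C9 aldehyde)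
Conditions: Dess–Martin periodinane (4.5 equiv), NaHCO3, CH2Cl2, 0 °C → rt
Reagents that add atoms: none
Why: Dess–Martin oxidation of all three alcohols restores the C1 enone and gives the C7 methyl ketone and the non-enolisable C9 aldehyde without over-oxidation.

Step 17
Reactants: 28 keto aldehyde enone (C1 enone with C7 methyl ketone and C9 aldehyde)
Product: 29 tricyclic dienedione (ring-B enone C7(=O)–C8=C9)
Conditions: KOH (0.5 equiv), MeOH, 25 → 50 °C
Reagents that add atoms: none
Why: Intramolecular aldol condensation: C8 is the only enolisable carbon that can reach an electrophile, because C6 and C9 are held syn on the cyclobutane while attack on ring A would need a trans-fused ring; dehydration removes the C9 carbinol that the core cannot control and closes ring B as an enone.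

Step 18
Reactants: 29 tricyclic dienedione (ring-B enone C7(=O)–C8=C9)
Product: 31 β-hydroxy ketone (C9 hydroxyl on the C11 side), via C9 pinacol boronate 30 (not isolated)
Conditions: CuCl (5 mol%), NaOt-Bu (10 mol%), (R,R)-2,3-bis(tert-butylmethylphosphino)quinoxaline (6 mol%), B2pin2 (1.1 equiv), MeOH (2 equiv), THF, 0 °C; then NaBO3·4H2O, THF–H2O, rt
Reagents that add atoms: sodium perborate, [Na+].[O-]OB=O
Why: Copper-catalysed asymmetric conjugate borylation adds a boryl group to the β-monosubstituted ring-B enone (the β,β-disubstituted ring-A enone reacts more slowly); because the two faces of C9 differ only through the remote C1=O versus C3–CH3, the chiral monovalent copper–bisphosphine complex decides the face, and stereoretentive oxidation gives the C9 hydroxyl.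

Step 19
Reactants: 31 β-hydroxy ketone (C9 hydroxyl on the C11 side); 32 (E)-2-methylbut-2-enal
Product: 33 C9 tiglate with free C7 hydroxyl
Conditions: SmI2 (0.3 equiv), 32 (6 equiv), THF, −10 °C
Reagents that add atoms: none
Why: Evans–Tishchenko reduction: the trivalent samarium alkoxide of the hemiacetal formed from the C9 hydroxyl and 32 passes its hydride to the C7 carbonyl through a six-membered chelate, so the C7 hydroxyl forms anti (trans) to the C9 oxygen while the aldehyde ends as the C9 tiglate with its E alkene untouched; the trans-1,3 arrangement on the ring should suppress acyl migration.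

Step 20
Reactants: 33 C9 tiglate with free C7 hydroxyl; 34 (Z)-2-methylbut-2-enoic acid
Product: 36 target diester, via mixed anhydride 35 (not isolated)
Conditions: 34 (3 equiv), 2,4,6-trichlorobenzoyl chloride (3 equiv), NEt3 (6 equiv), toluene, rt; then 33, 80 °C
Reagents that add atoms: none
Why: Yamaguchi-type acylation through the mixed anhydride, run without a nucleophilic amine catalyst, is the established way to make angelates of hindered alcohols without Z to E isomerisation.

## Compound list

1 | cyclohexa-1,3-diene | C1=CC=CCC1 | starting material
2 | 2,3-dioxabicyclo[2.2.2]oct-5-ene (endoperoxide) | C1=C[C@@H]2CC[C@H]1OO2 | intermediate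
3 | cis-cyclohex-2-ene-1,4-diol (meso) | O[C@H]1C=C[C@@H](O)CC1 | intermediate
4 | 2-methylpropanoyl chloride (isobutyryl chloride) | CC(C)C(=O)Cl | starting material
5 | cis-cyclohex-2-ene-1,4-diyl bis(2-methylpropanoate) (meso) | CC(C)C(=O)O[C@H]1C=C[C@@H](OC(=O)C(C)C)CC1 | intermediate
6 | dimethyl malonate | COC(=O)CC(=O)OC | starting material
7 | dimethyl 2-[(1R,4S)-4-(2-methylpropanoyloxy)cyclohex-2-en-1-yl]propanedioate | COC(=O)C(C(=O)OC)[C@H]1C=C[C@@H](OC(=O)C(C)C)CC1 | intermediate
8 | bis(trimethylsilyl ketene acetal) of 7 (malonate and isobutyrate both O-silylated) | COC(O[Si](C)(C)C)=C(C(=O)OC)[C@H]1C=C[C@@H](OC(O[Si](C)(C)C)=C(C)C)CC1 | intermediate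
9 | trimethylsilyl ester of 10 with the malonate still O-silylated | C[Si](C)(C)OC(=O)C(C)(C)[C@H]1C=CCC[C@H]1C(C(=O)OC)=C(OC)O[Si](C)(C)C | intermediate
10 | 2-[(1S,6R)-6-(1,3-dimethoxy-1,3-dioxopropan-2-yl)cyclohex-2-en-1-yl]-2-methylpropanoic acid | OC(=O)C(C)(C)[C@H]1C=CCC[C@H]1C(C(=O)OC)C(=O)OC | intermediate
11 | acid chloride of 10 | ClC(=O)C(C)(C)[C@H]1C=CCC[C@H]1C(C(=O)OC)C(=O)OC | intermediate
12 | dimethyl 2-[(1R,2S)-2-[1-[methoxy(methyl)amino]-2-methyl-1-oxopropan-2-yl]cyclohex-3-en-1-yl]propanedioate | CON(C)C(=O)C(C)(C)[C@H]1C=CCC[C@H]1C(C(=O)OC)C(=O)OC | intermediate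
13 | dimethyl 2-[(1R,2S)-2-[1-[methoxy(methyl)amino]-2-methyl-1-oxopropan-2-yl]-5-oxocyclohex-3-en-1-yl]propanedioate (C2 enone) | CON(C)C(=O)C(C)(C)[C@H]1C=CC(=O)C[C@H]1C(C(=O)OC)C(=O)OC | intermediate
14 | α-iodoenone: 13 with iodine on C3 (4-iodo-5-oxocyclohex-3-enyl ring), ring configuration as in 13 | CON(C)C(=O)C(C)(C)[C@H]1C=C(I)C(=O)C[C@H]1C(C(=O)OC)C(=O)OC | intermediate
15 | α-methyl enone: 13 with methyl on C3 (4-methyl-5-oxocyclohex-3-enyl ring), ring configuration as in 13 | CON(C)C(=O)C(C)(C)[C@H]1C=C(C)C(=O)C[C@H]1C(C(=O)OC)C(=O)OC | intermediate
16 | cis allylic alcohol: C2 carbinol of 15, hydroxyl cis to the C5 and C11 substituents | CON(C)C(=O)C(C)(C)[C@H]1C=C(C)[C@@H](O)C[C@H]1C(C(=O)OC)C(=O)OC | intermediate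
17 | methyl (1S,4R,5R,6R)-6-[1-[methoxy(methyl)amino]-2-methyl-1-oxopropan-2-yl]-8-methyl-3-oxo-2-oxabicyclo[3.3.1]non-7-ene-4-carboxylate (bridged malonate lactone; C4 of this name = C10, epimerisable) | CON(C)C(=O)C(C)(C)[C@H]1C=C(C)[C@@H]2C[C@H]1[C@H](C(=O)OC)C(=O)O2 | intermediate
18 | tert-butyldimethylsilyl ketene acetal of 17 (C10=C(OSi) inside the lactone ring) | CON(C)C(=O)C(C)(C)[C@H]1C=C(C)[C@@H]2C[C@H]1C(C(=O)OC)=C(O[Si](C)(C)C(C)(C)C)O2 | intermediate
19 | tert-butyldimethylsilyl ester of 20 | CON(C)C(=O)C(C)(C)[C@H]1[C@@H]2C(C)=CC[C@H]1[C@]2(C(=O)O[Si](C)(C)C(C)(C)C)C(=O)OC | intermediate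
20 | 6-(methoxycarbonyl)-2-methyl-7-[1-[methoxy(methyl)amino]-2-methyl-1-oxopropan-2-yl]bicyclo[3.1.1]hept-2-ene-6-carboxylic acid; acid on C10 syn to the C1–C3 bridge, ester on C10 and side chain on C5 both anti | CON(C)C(=O)C(C)(C)[C@H]1[C@@H]2C(C)=CC[C@H]1[C@]2(C(=O)O)C(=O)OC | intermediate
21 | acyl imidazolide of 20 | CON(C)C(=O)C(C)(C)[C@H]1[C@@H]2C(C)=CC[C@H]1[C@]2(C(=O)n3ccnc3)C(=O)OC | intermediate
22 | hydroxymethyl ester: 20 with the C10 acid reduced to CH2OH (syn to C1–C3) | CON(C)C(=O)C(C)(C)[C@H]1[C@@H]2C(C)=CC[C@H]1[C@]2(CO)C(=O)OC | intermediate
23 | triflate of 22 | CON(C)C(=O)C(C)(C)[C@H]1[C@@H]2C(C)=CC[C@H]1[C@]2(COS(=O)(=O)C(F)(F)F)C(=O)OC | intermediate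
24 | C10-methyl ester: methyl 2,6-dimethyl-7-[1-[methoxy(methyl)amino]-2-methyl-1-oxopropan-2-yl]bicyclo[3.1.1]hept-2-ene-6-carboxylate (C10 methyl syn to C1–C3) | CON(C)C(=O)C(C)(C)[C@H]1[C@@H]2C(C)=CC[C@H]1[C@]2(C)C(=O)OC | intermediate
25 | ring-A enone: 24 with C1 oxidised to the ketone | CON(C)C(=O)C(C)(C)[C@H]1[C@@H]2C(C)=CC(=O)[C@H]1[C@]2(C)C(=O)OC | intermediate
26 | diol aldehyde: C1 allylic alcohol (hydroxyl on the C10 side), C9 CH2OH, C7 aldehyde | O=CC(C)(C)[C@H]1[C@@H]2C(C)=C[C@@H](O)[C@H]1[C@]2(C)CO | intermediate
27 | triol: 26 with C7 as CH(OH)CH3 (both C7 epimers) | CC(O)C(C)(C)[C@H]1[C@@H]2C(C)=C[C@@H](O)[C@H]1[C@]2(C)CO | intermediate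
28 | keto aldehyde enone: C1 enone, C7 methyl ketone, C9 aldehyde | CC(=O)C(C)(C)[C@H]1[C@@H]2C(C)=CC(=O)[C@H]1[C@]2(C)C=O | intermediate
29 | tricyclic dienedione: longipina-2,8-diene-1,7-dione (ring B closed, C8=C9) | O=C1C=C[C@@]2(C)[C@@H]3C(=O)C=C(C)[C@H]2[C@@H]3C1(C)C | intermediate
30 | C9 pinacol boronate of the ring-B ketone | O=C1C[C@@H](B2OC(C)(C)C(C)(C)O2)[C@@]3(C)[C@@H]4C(=O)C=C(C)[C@H]3[C@@H]4C1(C)C | intermediate
31 | 9-hydroxylongipin-2-ene-1,7-dione (C9 hydroxyl on the C11 side) | O=C1C[C@@H](O)[C@@]2(C)[C@@H]3C(=O)C=C(C)[C@H]2[C@@H]3C1(C)C | intermediate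
32 | (E)-2-methylbut-2-enal | C/C=C(\C)C=O | starting material
33 | C9 tiglate with free C7 hydroxyl (C7–OH trans to C9–O) | O[C@@H]1C[C@@H](OC(=O)/C(C)=C/C)[C@@]2(C)[C@@H]3C(=O)C=C(C)[C@H]2[C@@H]3C1(C)C | intermediate
34 | (Z)-2-methylbut-2-enoic acid (angelic acid) | C/C=C(/C)C(=O)O | starting material
35 | mixed anhydride of 34 with 2,4,6-trichlorobenzoic acid | C/C=C(/C)C(=O)OC(=O)c1c(Cl)cc(Cl)cc1Cl | intermediate
36 | target: 7-angeloyloxy-9-tigloyloxylongipin-2-en-1-one (CNP0236543.4) | C/C=C(/C)C(=O)O[C@@H]1C[C@@H](OC(=O)/C(C)=C/C)[C@@]2(C)[C@@H]3C(=O)C=C(C)[C@H]2[C@@H]3C1(C)C | target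

## Step count and least certain steps

Total step count: 20. Longest linear sequence: 20 steps (from 1; the route is linear).

**Step 10 (key step).** The [3,3] shift may simply not take place. The equilibrium may not favour the strained bicycle with its syn-1,3 contact between C6 and the C10 ester. The malonate-type ketene acetal is a weak Claisen donor. The silyl triflate may instead ionise the allylic C2–O bond, leading to a diene or to migration of the lactone oxygen to C4.

Fallback, known chemistry only, from 12 back to 20:
- Epoxidise 12 with m-chloroperbenzoic acid anti to both ring substituents to give the C3–C4 epoxide F1.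
- Treat with NaH in THF: the malonate anion opens the epoxide at C4 in a trans-diaxial 4-exo-tet closure (the epoxynitrile type of cyclisation) to give the cyclobutanol diester F2.
- Oxidise with Dess–Martin periodinane to the C3 ketone F3.
- Convert with KN(SiMe3)2 and PhNTf2 to the enol triflate F4; only C2 can enolise.
- Stille methylation (Me4Sn, Pd(PPh3)4, LiCl) gives the C2=C3 methyl alkene diester F5.
- Monohydrolyse with LiOH the less shielded ester syn to the C1–C3 bridge (the anti ester lies next to C6), which returns the route at 20.

The cost is loss of the tether's built-in differentiation of the two carboxyls.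

**Step 6.** Regiocontrol in the radical C–H abstraction may be lost, through attack at the tertiary C5–H with allylic transposition or at the malonate C–H.

Fallback from 12 back to 13: Pd(OAc)2-catalysed allylic acetoxylation (p-benzoquinone, AcOH) goes through a π-allyl complex formed at the unhindered methylene and is attacked at the terminus remote from C5, giving the C2 allylic acetate F6. K2CO3 in MeOH gives the allylic alcohol F7, and Dess–Martin oxidation gives 13.

**Step 12.** Hydride displacement at the neopentyl carbon may be slow. The triflate may then be consumed by participation of the C2=C3 π bond or by ionisation with ring expansion.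

Fallback from 22 back to 24: oxidise 22 with Dess–Martin periodinane to the aldehyde F8, convert it with ethane-1,2-dithiol and BF3·OEt2 to the dithiolane F9, and desulfurise with deactivated Raney Ni (Mozingo reduction) to 24.

**Step 18.** Face selectivity may be poor if the catalyst cannot discriminate at the neopentyl β-carbon. Borylation of the ring-A enone may compete.

Fallback from 29 back to 31: run the conjugate borylation and oxidation with an achiral copper–bisphosphine catalyst and separate the C9 epimers. The wanted epimer is 31. The 9-epimer F10 is returned to 29 by mesylation and elimination (MsCl, NEt3) and resubmitted, so C9 is secured by separation and recycling instead of by catalyst control.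

**Step 19.** Hydride transfer from the hemiacetal of a conjugated aldehyde may be slow, leaving time for retro-aldol opening of 31 or reduction of the enal.

Fallback from 31 to 36:
- Evans–Tishchenko reduction with acetaldehyde (SmI2 cat.) gives the C9 acetate with free C7 hydroxyl F11.
- Yamaguchi acylation with 34 gives the acetate angelate F12.
- Brief K2CO3/MeOH at 0 °C removes the unhindered acetate in preference to the hindered conjugated ester, giving the C7 angelate C9 alcohol F13; isomerisation of the angelate must be watched.
- (E)-2-Methylbut-2-enoyl chloride and pyridine then give 36.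

## Further compounds

F1 | step 10 | C3–C4 epoxide of 12, oxygen anti to the C5 and C11 substituents | CON(C)C(=O)C(C)(C)[C@H]1[C@@H]2O[C@@H]2CC[C@H]1C(C(=O)OC)C(=O)OC
F2 | step 10 | dimethyl 2-hydroxy-7-[1-[methoxy(methyl)amino]-2-methyl-1-oxopropan-2-yl]bicyclo[3.1.1]heptane-6,6-dicarboxylate (hydroxyl on C3 of the target numbering, on the C5 side) | CON(C)C(=O)C(C)(C)[C@H]1[C@@H]2[C@H](O)CC[C@H]1C2(C(=O)OC)C(=O)OC
F3 | step 10 | C3 ketone from F2 | CON(C)C(=O)C(C)(C)[C@H]1[C@@H]2C(=O)CC[C@H]1C2(C(=O)OC)C(=O)OC
F4 | step 10 | enol triflate of F3 (C2=C3) | CON(C)C(=O)C(C)(C)[C@H]1[C@@H]2C(OS(=O)(=O)C(F)(F)F)=CC[C@H]1C2(C(=O)OC)C(=O)OC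
F5 | step 10 | dimethyl 2-methyl-7-[1-[methoxy(methyl)amino]-2-methyl-1-oxopropan-2-yl]bicyclo[3.1.1]hept-2-ene-6,6-dicarboxylate | CON(C)C(=O)C(C)(C)[C@H]1[C@@H]2C(C)=CC[C@H]1C2(C(=O)OC)C(=O)OC
F6 | step 6 | C2 allylic acetate of 12 (either C2 epimer) | CON(C)C(=O)C(C)(C)[C@H]1C=CC(OC(C)=O)C[C@H]1C(C(=O)OC)C(=O)OC
F7 | step 6 | C2 allylic alcohol of 12 (either C2 epimer) | CON(C)C(=O)C(C)(C)[C@H]1C=CC(O)C[C@H]1C(C(=O)OC)C(=O)OC
F8 | step 12 | aldehyde from 22 (C10 formyl syn to C1–C3) | CON(C)C(=O)C(C)(C)[C@H]1[C@@H]2C(C)=CC[C@H]1[C@]2(C=O)C(=O)OC
F9 | step 12 | 1,3-dithiolane of F8 | CON(C)C(=O)C(C)(C)[C@H]1[C@@H]2C(C)=CC[C@H]1[C@]2(C3SCCS3)C(=O)OC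
F10 | step 18 | 9-epimer of 31 (C9 hydroxyl on the C4 side) | O=C1C[C@H](O)[C@@]2(C)[C@@H]3C(=O)C=C(C)[C@H]2[C@@H]3C1(C)C
F11 | step 19 | C9 acetate with free C7 hydroxyl | O[C@@H]1C[C@@H](OC(C)=O)[C@@]2(C)[C@@H]3C(=O)C=C(C)[C@H]2[C@@H]3C1(C)C
F12 | step 19 | C9 acetate C7 angelate | C/C=C(/C)C(=O)O[C@@H]1C[C@@H](OC(C)=O)[C@@]2(C)[C@@H]3C(=O)C=C(C)[C@H]2[C@@H]3C1(C)C
F13 | step 19 | C7 angelate with free C9 hydroxyl | C/C=C(/C)C(=O)O[C@@H]1C[C@@H](O)[C@@]2(C)[C@@H]3C(=O)C=C(C)[C@H]2[C@@H]3C1(C)C
A1 | alternative 1 | (2E,6E)-8-(tert-butyldimethylsilyloxy)-10,10-(ethylenedioxy)-3,7,11-trimethyldodeca-2,6-dienoyl chloride | ClC(=O)/C=C(\C)CC/C=C(\C)[C@H](O[Si](C)(C)C(C)(C)C)CC1(OCCO1)C(C)C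
A2 | alternative 1 | 7-methyl-2-methylenebicyclo[3.1.1]heptan-6-one carrying the C9–C6 side chain on C10 | O=C1[C@@H]2C(=C)CC[C@H]1[C@]2(C)[C@H](O[Si](C)(C)C(C)(C)C)CC3(OCCO3)C(C)C
A3 | alternative 2 | bis(trimethylsilyl enol ether) of the cis-fused bicyclo[5.4.0]undecene-1,9-dione with C7 dioxolane | C[Si](C)(C)OC1=C(C)[C@H]2C(C)=CC(O[Si](C)(C)C)=C[C@H]2C(C)(C)C3(OCCO3)C1
A4 | alternative 2 | tricyclic longipin-2-ene-1,9-dione with C7 dioxolane | O=C1CC2(OCCO2)C(C)(C)[C@H]3[C@@H]4C(C)=CC(=O)[C@H]3[C@]14C
A5 | alternative 3 | 5,5-disubstituted 1-(trimethylsilyloxy)-3-methylcyclopentadiene with the C9–C6 tether ending in an (E)-nitroalkene | C[Si](C)(C)OC1=CC(C)=C[C@@]1(C)[C@H](O[Si](CC)(CC)CC)C[C@@H](O[Si](C)(C)C(C)(C)C)C(C)(C)/C=C/[N+](=O)[O-]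
A6 | alternative 3 | endo-nitro norbornene with bridgehead silyloxy C1, one-carbon bridge C10 and ring B closed | C[Si](C)(C)O[C@]12C=C(C)[C@H]([C@@]1(C)[C@H](O[Si](CC)(CC)CC)C[C@@H](O[Si](C)(C)C(C)(C)C)C3(C)C)[C@H]3[C@H]2[N+](=O)[O-]
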